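**Assumption:** the target has no stereocentre and no stereogenic double bond, so "the single enantiomer given" is read as the one achiral constitution CCCCCCCCCCCCCCCCCCCC(=O)OCc1ccccc1.

## The problem

Benzyl eicosanoate 7 is a straight C20 saturated acyl chain on a benzyl ester. It has no stereocentre and no ring other than the phenyl ring, so nothing has to be controlled in space. What has to be solved is the chain: nineteen sp3 carbons (C2–C20, counted from the ester carbonyl C1) joined by C–C bonds with no functional group to mark where two pieces could be joined. The chain length must be exact, because the C18, C19, C21 and C22 homologues of 7 cannot practically be separated from it. The building blocks must therefore be homologue-pure, and the joining reaction must not be able to move or lose carbons. The one sensitive group is the benzyl ester: the O–CH2Ph bond is lost on hydrogenolysis, the acyl–O bond to alkoxide, hydroxide or hard carbon nucleophiles, and the benzylic C–H bonds are open to oxidation. This rules out "alkene, then H2/Pd" unless the ester is put on last.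

The feature that makes the key step possible is the C3–C4 bond. It joins two primary CH2 carbons: C3 lies β to the ester carbonyl C1, and C4 heads an unbranched C17 alkyl group. Each can be drawn as having carried a carboxyl group, C3 in a succinic half ester and C4 in stearic acid. Both are then unstabilised primary radicals, the kind that anodic decarboxylation couples instead of oxidising further. The phenyl ring is insulated from this bond by the CH2–O–C(=O) link and need not take part.

## Retrosynthesis

**Disconnection 1 (7 ⇒ 3 + 4, through the carboxylates 5 and 6).** The C3–C4 bond of 7 is cut homolytically, and each carbon is given back a carboxyl group. This leads to 4-(benzyloxy)-4-oxobutanoic acid 3 (monobenzyl succinate) and octadecanoic acid 4 (stearic acid), which react as their potassium salts 5 and 6 in a mixed Kolbe electrolysis. The neighbouring cuts are weaker: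
- Cutting C1–O leaves the whole C20 chain to be bought.
- Cutting C2–C3 would need the rare odd-numbered C19 acid.
- Cutting C5–C6 would need an adipic half ester, which can only be made statistically from the diacid.
- Only the C3–C4 cut pairs a bulk even-numbered fatty acid (C18) with a C4 half ester that comes from a cyclic anhydride with no statistical problem.

The C27 target thus falls into a bought commodity acid 4 and a C11 half ester 3, and the benzyl ester is already in place, so the coupling product is the target itself. The net change, stearate plus two carbons at the carboxyl end, is the same as in the biosynthetic elongation of stearate to arachidate, but is reached through radicals of like polarity. The forward reaction must meet three demands: cross-coupling must outrun the two homocouplings, the radicals must couple and not be oxidised to cations, and the benzyl ester must survive at both electrodes.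

**Disconnection 2 (3 ⇒ 1 + 2).** The acyl–O bond of the half ester 3 is cut, giving succinic anhydride 1 and benzyl alcohol 2. The ring of 1 desymmetrises the C4 diacid by itself: one acylation opens the ring and releases a free carboxyl group that is no acylating agent, so the reaction stops at the monoester. Both precursors are commodity chemicals. The forward reaction only has to go to completion and give 3 free of 2, since an alcohol would be oxidised at the anode in the next step.

## Roads not taken

**Alternative 1:** Cut the acyl–O bond C1–O of 7, the most obvious route. Eicosanoic acid A1 would be esterified with 2 under acid catalysis or with a carbodiimide. This is one step shorter than the chosen plan if A1 is bought, and it would be the practical choice for mere supply. It is set aside because it builds no C–C bond: the whole chain problem is handed to the supplier of A1, a minor natural fatty acid, whereas 4 is a bulk oleochemical. The chosen plan makes the skeleton from C18 and C4 feedstocks with the ester already present, and it is modular: another fatty acid or another cyclic anhydride gives any homologue or a labelled C1–C3 unit by the same two steps.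

**Alternative 2:** Cut C10–C11 as a double bond. Olefin cross-metathesis of benzyl undec-10-enoate A2 with undec-1-ene A3 on a ruthenium carbene would give benzyl eicos-10-enoate A4 as an E/Z mixture, followed by saturation of the alkene. This has three weaknesses:
- Both partners are unhindered terminal alkenes, so the metathesis is as statistical as the Kolbe coupling.
- Ruthenium hydrides formed from the catalyst can migrate the double bonds before metathesis, which would give C19 and C21 homologues that cannot be removed.
- The alkene of A4 must be reduced without hydrogenolysis of the O-benzyl bond, which excludes H2/Pd and needs diimide or a homogeneous catalyst.

The route needs three steps (ester A2, metathesis, reduction) and introduces an unsaturation only to erase it. The chosen plan reaches the saturated chain directly in two.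

**Alternative 3:** Cut C6–C7 in the polar sense. Tetradecylmagnesium bromide A5 would be coupled with benzyl 6-bromohexanoate A6 under copper catalysis (Kochi-type sp3–sp3 coupling). The two carbons must first be given opposite polarity: one chain becomes a halide on an ester, the other a halide turned into a Grignard reagent, which makes three operations with halogen and magnesium waste. A5 is in principle incompatible with the benzyl ester of A6 and of the product (ketone and tertiary alcohol formation), so the step relies only on a rate difference at low temperature; Wurtz-type homocoupling also competes. In the chosen plan both carbons enter at the same polarity and oxidation level, as free carboxylic acids in wet methanol, and no reagent present can attack the ester carbonyl.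

Key step: step 2

## Route

Step 1
Reactants: 1 succinic anhydride (oxolane-2,5-dione); 2 benzyl alcohol
Product: 3 4-(benzyloxy)-4-oxobutanoic acid (monobenzyl succinate)
Conditions: 1 (1.1 equiv), 2 (1.0 equiv), DMAP (5 mol%), toluene, 80 °C; extraction into aq. NaHCO3, washing with ether, acidification, crystallisation
Reagents that add atoms: none
Why: DMAP-catalysed alcoholysis of a cyclic anhydride (nucleophilic acyl substitution) is an addition with no co-product and stops at the half ester because the carboxyl group set free is not an acylating agent; the bicarbonate extraction should remove every trace of neutral 2 before the electrolysis.

Step 2
Reactants: 3 4-(benzyloxy)-4-oxobutanoic acid (monobenzyl succinate); 4 octadecanoic acid (stearic acid, homologue-pure grade)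
Product: 7 benzyl eicosanoate, via potassium 4-(benzyloxy)-4-oxobutanoate 5 (not isolated), via potassium octadecanoate 6 (not isolated)
Conditions: 3 (4 equiv), 4 (1 equiv), KOH (10 mol% of total CO2H), MeOH, 45 °C, undivided cell, smooth Pt anode, stainless-steel cathode, constant current ca. 0.2 A cm−2, vigorous stirring, current stopped while the electrolyte is still faintly acidic; NaHCO3 wash, chromatography
Reagents that add atoms: none
Why: This is a mixed (crossed) Kolbe electrolysis, the classical anodic chain extension of a fatty acid with an alkyl hydrogen succinate, here run with the benzyl half ester. The carboxylates 5 and 6 adsorb on platinum at high current density, are oxidised by one electron each to acyloxy radicals and lose CO2 at once, giving the 3-(benzyloxy)-3-oxopropyl radical from 5 and the heptadecyl radical from 6; their combination at the electrode surface forms the C3–C4 bond, while the cathode reduces carboxyl protons to H2 and so regenerates the carboxylates. No ring is closed and no stereocentre is formed. Cross-selectivity is statistical, so the cheap half ester 3 is used in fourfold excess; most heptadecyl radicals should then meet the C3 radical, and the main by-product should be the symmetrical diester from homocoupling of the C3 radical, which is more polar than 7 and separable on silica. Both radicals are primary and carry no α-donor, so further oxidation to cations (Hofer–Moest path) should be minor on smooth Pt in weakly acidic methanol. The benzyl ester should survive at the anode because the carboxylate layer at the Kolbe potential keeps solvent, arene and neutral ester away from the surface. It should survive in solution because the excess of free acid leaves no methoxide for transesterification, and at the cathode because proton reduction occurs far positive of ester reduction and steel does not catalyse hydrogenolysis. A 1,5-hydrogen shift from the benzylic CH2 to the C3 radical would need the disfavoured E conformation of the ester and should not compete with radical combination.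

## Compound list

1 | succinic anhydride (oxolane-2,5-dione) | O=C1CCC(=O)O1 | starting material
2 | benzyl alcohol (phenylmethanol) | OCc1ccccc1 | starting material
3 | 4-(benzyloxy)-4-oxobutanoic acid (monobenzyl succinate) | OC(=O)CCC(=O)OCc1ccccc1 | intermediate
4 | octadecanoic acid (stearic acid) | CCCCCCCCCCCCCCCCCC(=O)O | starting material
5 | potassium 4-(benzyloxy)-4-oxobutanoate | [K+].[O-]C(=O)CCC(=O)OCc1ccccc1 | intermediate (not isolated)
6 | potassium octadecanoate | CCCCCCCCCCCCCCCCCC(=O)[O-].[K+] | intermediate (not isolated)
7 | benzyl eicosanoate (eicosanoic acid phenylmethyl ester) | CCCCCCCCCCCCCCCCCCCC(=O)OCc1ccccc1 | target

## Step count and risks

Total step count: 2. Longest linear sequence: 2 steps (1 → 3 → 7); 4 enters in step 2. The route has only two steps, so both are assessed.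

**Step 2 (key step).** Three processes are most likely to lower the outcome:
- Homocoupling and disproportionation of the two radicals, which are inherent in a statistical radical coupling.
- Passivation of the anode by a film of long-chain material. The potential then drops below the Kolbe region, and solvent oxidation takes over.
- Loss of the benzyl group, by methanolysis in the alkaline layer at the cathode if stirring is poor or the current runs after the acids are used up, or by benzylic oxidation at a poorly covered anode.

Fallback: a reductive decarboxylative Giese addition, which turns the same heptadecyl radical onto a polarity-matched acceptor and needs neither electrodes nor methanol nor compound 3. It sets out from 4. This is condensed with N-hydroxyphthalimide (N,N'-diisopropylcarbodiimide, cat. DMAP, CH2Cl2) to the redox-active ester 1,3-dioxoisoindolin-2-yl octadecanoate F1. Irradiation of F1 with benzyl acrylate F2, Ru(bpy)3Cl2 (cat.), Hantzsch ester and iPr2NEt in CH2Cl2 under blue light should fragment it to CO2, phthalimide and the heptadecyl radical. This nucleophilic radical adds to the β-carbon of F2, and the α-ester radical is reduced by hydrogen transfer from the Hantzsch ester, forming the same C3–C4 bond. The fallback comes back to the route at 7.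

**Step 1.** The most likely faults are incomplete acylation, which leaves 2 to be carried into the electrolysis and oxidised at the anode, and slow equilibration of the half ester to diester and diacid on prolonged heating. Fallback: desymmetrisation from the diester side. It sets out from 1 and 2. Heating 1 with an excess of 2 and catalytic TsOH in toluene with removal of water should give dibenzyl succinate F3. Selective monohydrolysis with one equivalent of KOH in THF–water at 0 °C, then acidification, should stop at the half ester because the carboxylate formed shields the second ester group. The fallback comes back to the route at 3.

## Further compounds

F1 | step 2 | 1,3-dioxoisoindolin-2-yl octadecanoate (N-hydroxyphthalimide ester of stearic acid) | CCCCCCCCCCCCCCCCCC(=O)ON1C(=O)c2ccccc2C1=O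
F2 | step 2 | benzyl acrylate (benzyl prop-2-enoate, purchased coupling partner) | C=CC(=O)OCc1ccccc1
F3 | step 1 | dibenzyl succinate (dibenzyl butanedioate) | O=C(CCC(=O)OCc1ccccc1)OCc1ccccc1
A1 | alternative 1 | eicosanoic acid (arachidic acid) | CCCCCCCCCCCCCCCCCCCC(=O)O
A2 | alternative 2 | benzyl undec-10-enoate | C=CCCCCCCCCC(=O)OCc1ccccc1
A3 | alternative 2 | undec-1-ene | C=CCCCCCCCCC
A4 | alternative 2 | benzyl eicos-10-enoate (E/Z mixture) | CCCCCCCCCC=CCCCCCCCCC(=O)OCc1ccccc1
A5 | alternative 3 | tetradecylmagnesium bromide | CCCCCCCCCCCCCC[Mg]Br
A6 | alternative 3 | benzyl 6-bromohexanoate | BrCCCCCC(=O)OCc1ccccc1
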